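The five-membered ring is opened retrosynthetically at C4–C5. Its only stereocentre, quaternary C1 (OMe, CO2Me), is carried over intact from C1 of (−)-quinic acid; ring atoms C2–C4 and C5 are the quinic carbons C6, C5, C4 and C2, and the cinnamoyl carbonyl carbon is quinic C3. One operation, periodate cleavage of the cis-3,4-diol followed by aldol addition of the CH2CHO arm to the second aldehyde, shrinks the cyclohexane to the cyclopentane and expels C3 as the formyl group on C5. The precursor is a methyl quinate with methyl ethers on O1 and O5, a silyl ether already installed at C6, and the free cis-diol.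

Key step: step 10

Numbering: cyclohexanes are numbered as quinic acid (C1 bears the carboxyl group); cyclopentanes carry the target numbering (C1 quaternary, C2 and C3 the later enol ether carbons, C4 the later ketone, C5 the side-chain carbon).
Design remark: the C2 oxygen is introduced on the cyclohexanone, which has a single α-methylene, and O5 is methylated at that stage, so that after the ring contraction only an addition, one deprotection, one oxidation and one O-methylation remain.
Assumption: the centres created at quinic C5 and C6 and at ring atoms C4 and C5 all become sp2 in the target, so they are carried as epimer mixtures and only C1 has to stay defined.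

Step 1
Reactants: 1 (−)-quinic acid
Product: 2 3,4-O-isopropylidenequinic acid 1,5-lactone
Conditions: 2,2-dimethoxypropane, acetone, TsOH·H2O (cat.), reflux
Reagents that add atoms: 2,2-dimethoxypropane, COC(C)(C)OC
Why: Acid-catalysed ketalisation protects the only cis-vicinal diol (O3/O4) while the carboxyl group lactonises onto O5, a known one-pot reaction of quinic acid that leaves the tertiary 1-OH as the single free hydroxyl and touches no stereocentre.

Step 2
Reactants: 2 3,4-O-isopropylidenequinic acid 1,5-lactone
Product: 3 1-O-methyl-3,4-O-isopropylidenequinic acid 1,5-lactone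
Conditions: NaH, MeI, DMF, 0 °C to rt
Reagents that add atoms: iodomethane, CI
Why: Williamson etherification of the tertiary alkoxide; the bicyclic lactone has no α-hydrogen and C1 is a bridgehead, so neither epimerisation nor elimination can compete.

Step 3
Reactants: 3 1-O-methyl-3,4-O-isopropylidenequinic acid 1,5-lactone
Product: 4 methyl 3,4-O-isopropylidene-1-O-methylquinate (5-OH free)
Conditions: NaOMe (cat.), MeOH, 0 °C to rt
Reagents that add atoms: methanol, CO
Why: Base-catalysed transesterification (lactone methanolysis) under equilibrium control in methanol installs the methyl ester of the target and frees O5 as the only hydroxyl.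

Step 4
Reactants: 4 methyl 3,4-O-isopropylidene-1-O-methylquinate
Product: 5 methyl 5-dehydro-3,4-O-isopropylidene-1-O-methylquinate (ketone at C5)
Conditions: Dess–Martin periodinane, pyridine, CH2Cl2, 0 °C to rt
Reagents that add atoms: none
Why: Dess–Martin oxidation of the single secondary alcohol under buffered, non-basic conditions should give the ketone without β-elimination of the C1 methoxy group.

Step 5
Reactants: 5 methyl 5-dehydro-3,4-O-isopropylidene-1-O-methylquinate
Product: 6 tert-butyldimethylsilyl enol ether of 5 with the C5=C6 double bond
Conditions: TBSOTf, Et3N, CH2Cl2, −78 to 0 °C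
Reagents that add atoms: tert-butyldimethylsilyl trifluoromethanesulfonate, CC(C)(C)[Si](C)(C)OS(=O)(=O)C(F)(F)F
Why: Soft enolisation with a silyl triflate and a tertiary amine should form the silyl enol ether towards the only α-methylene (C6), the ring-fusion α-alkoxy methine at C4 being kinetically much less accessible; no free enolate is generated, so the β-methoxy group at C1 is not expelled.

Step 6
Reactants: 6 tert-butyldimethylsilyl enol ether of 5
Product: 7 methyl 6-(tert-butyldimethylsilyloxy)-5-dehydro-3,4-O-isopropylidene-1-O-methylquinate (C6 epimers)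
Conditions: mCPBA, CH2Cl2, −20 °C to rt
Reagents that add atoms: 3-chloroperoxybenzoic acid, OOC(=O)c1cccc(Cl)c1
Why: Rubottom oxidation, in which the peracid epoxidises the electron-rich enol ether and the silyloxy oxirane rearranges with a 1,4-silyl shift to the α-silyloxy ketone, places the future C2 oxygen of the target; the new C6 centre is not controlled because it ends up sp2.

Step 7
Reactants: 7 methyl 6-(tert-butyldimethylsilyloxy)-5-dehydro-3,4-O-isopropylidene-1-O-methylquinate
Product: 8 methyl 6-(tert-butyldimethylsilyloxy)-3,4-O-isopropylidene-1-O-methylquinate-type alcohol with free 5-OH (C5/C6 epimers)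
Conditions: NaBH4, MeOH, −40 to 0 °C
Reagents that add atoms: none
Why: Borohydride reduction is chemoselective for the ketone over the hindered ester, the cold protic medium keeps the alkoxide protonated so that the neighbouring silyl group should not migrate, and either C5 epimer serves because this carbon becomes sp2 later.

Step 8
Reactants: 8 5-hydroxy compound
Product: 9 methyl 6-(tert-butyldimethylsilyloxy)-3,4-O-isopropylidene-1,5-di-O-methylquinate-type ether (C5/C6 epimers)
Conditions: MeOTf, 2,6-di-tert-butyl-4-methylpyridine, CH2Cl2, rt
Reagents that add atoms: methyl trifluoromethanesulfonate, COS(=O)(=O)C(F)(F)F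
Why: O-Methylation with methyl triflate and a hindered non-nucleophilic pyridine base forms no alkoxide, which excludes silyl migration and relactonisation onto the C1 ester while installing the methyl ether that becomes the C3 methoxy group of the target.

Step 9
Reactants: 9 acetonide methyl ether
Product: 10 methyl (1S)-6-(tert-butyldimethylsilyloxy)-3,4-dihydroxy-1,5-dimethoxycyclohexane-1-carboxylate (C1/C3/C4 as in quinic acid with the 3,4-cis-diol; C5/C6 epimers)
Conditions: AcOH/H2O (4:1), 45 °C
Reagents that add atoms: none
Why: Mild acid hydrolysis cleaves the cis-fused dioxolane, whereas the neopentyl-type secondary silyl ether between C1 and C5 hydrolyses far more slowly and the methyl ethers are inert, so the only vicinal diol of the molecule is set free.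

Step 10
Reactants: 10 methyl (1S)-6-(tert-butyldimethylsilyloxy)-3,4-dihydroxy-1,5-dimethoxycyclohexane-1-carboxylate
Product: 12 methyl (1S)-2-(tert-butyldimethylsilyloxy)-5-formyl-4-hydroxy-1,3-dimethoxycyclopentane-1-carboxylate, via dialdehyde 11 (not isolated)
Conditions: NaIO4 on silica gel, CH2Cl2, rt; filter; then L-proline (30 mol%), DMSO, rt
Reagents that add atoms: none
Why: NaIO4 cleaves the only vicinal diol, the cis-diol at quinic C3/C4, to dialdehyde 11, and L-proline then forms an enamine from the unbranched CH2CHO arm whose α-carbon (quinic C2) adds to the α-methoxy aldehyde (quinic C4) before hydrolysis releases the β-hydroxy aldehyde. The closest known reaction type is the amine-catalysed intramolecular aldol addition of a dialdehyde made by glycol cleavage, the established ring contraction of cyclohexane-1,2-diols to cyclopentane carbaldehydes. The cyclopentane closes in a 5-exo-trig mode with the enamine double bond exocyclic to the new ring (5-enolexo), which forms the C4–C5 bond and leaves quinic C3 outside the ring as the formyl group. The two new stereocentres, carbinol C4 and formyl-bearing C5, are set by the proline enamine transition state together with the neighbouring C3 methoxy group, but no particular outcome is needed because both carbons become sp2; C1 takes no part and keeps the quinic acid configuration. The step needs donor/acceptor selectivity, and the substrate provides it: only the CH2CHO aldehyde condenses readily with the amine, the α-branched α-methoxy aldehyde is the more electrophilic carbonyl, and the reverse closure would have to build a fully substituted carbon. Neutral conditions at room temperature and a short reaction time are chosen so that the aldol is not dehydrated and the enamine does not expel the methoxy group at C1.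

Step 11
Reactants: 12 methyl (1S)-2-(tert-butyldimethylsilyloxy)-5-formyl-4-hydroxy-1,3-dimethoxycyclopentane-1-carboxylate; 13 (E)-β-bromostyrene
Product: 14 methyl (1S)-2-(tert-butyldimethylsilyloxy)-4-hydroxy-5-[(2E)-1-hydroxy-3-phenylprop-2-en-1-yl]-1,3-dimethoxycyclopentane-1-carboxylate
Conditions: CrCl2 (4 equiv), NiCl2 (2 mol%), DMF, rt
Reagents that add atoms: none
Why: Nozaki–Hiyama–Kishi reaction, in which the nickel-catalysed alkenylchromium reagent (trivalent chromium) adds only to the aldehyde, tolerates the free hydroxyl, ester and silyl ether, keeps the E geometry of the bromide and gives a weakly basic chromium alkoxide that should neither undergo retro-aldol cleavage nor lactonise; the new carbinol centre is uncontrolled and is oxidised later.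

Step 12
Reactants: 14 silyl ether diol
Product: 15 methyl (1S)-2,4-dihydroxy-5-[(2E)-1-hydroxy-3-phenylprop-2-en-1-yl]-1,3-dimethoxycyclopentane-1-carboxylate
Conditions: HF·pyridine, pyridine, THF, 0 °C to rt
Reagents that add atoms: none
Why: Fluoride cleavage of the silyl ether with pyridine-buffered HF·pyridine frees the C2 hydroxyl without generating an alkoxide, which should keep the side-chain hydroxyl from lactonising onto the C1 ester.

Step 13
Reactants: 15 triol
Product: 16 methyl (1S,5Z)-2-hydroxy-5-[(2E)-1-hydroxy-3-phenylprop-2-en-1-ylidene]-1,3-dimethoxy-4-oxocyclopent-2-ene-1-carboxylate (dienol form of the 2,4-dioxo-5-cinnamoyl compound)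
Conditions: IBX (6 equiv), DMSO, rt
Reagents that add atoms: none
Why: IBX oxidation of all three secondary alcohols (allylic, ring C4 and hindered ring C2) without base is a known way to turn 1,3-diols and β-hydroxy ketones into β-dicarbonyl compounds, and the product should settle as the dienol in which C2, C3 and C5 are sp2, so that methanol cannot be eliminated from C1.

Step 14
Reactants: 16 dienol triketone
Product: 17 methyl (1S,5Z)-5-[(2E)-1-hydroxy-3-phenylprop-2-en-1-ylidene]-1,2,3-trimethoxy-4-oxocyclopent-2-ene-1-carboxylate (target)
Conditions: TMSCHN2 (1.05 equiv), toluene/MeOH (4:1), −20 to 0 °C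
Reagents that add atoms: (trimethylsilyl)diazomethane, C[Si](C)(C)C=[N+]=[N-]
Why: O-Methylation by a diazoalkane goes to the most acidic hydroxyl, here the ring 2-hydroxy enone (a vinylogous carboxylic acid) rather than the hydrogen-bonded enol of the cinnamoyl β-diketone, and reaction through O2 is preferred because O4 is engaged as the acceptor of that hydrogen bond; C1 is untouched.

Compound list
1 | (−)-quinic acid, (1S,3R,4S,5R)-1,3,4,5-tetrahydroxycyclohexane-1-carboxylic acid | C1[C@@H](O)[C@@H](O)[C@H](O)C[C@@]1(C(=O)O)O | starting material
2 | 3,4-O-isopropylidenequinic acid 1,5-lactone (acetonide on O3/O4, lactone to O5, 1-OH free) | C1[C@@H](OC(C)(C)O2)[C@@H]2[C@H](O3)C[C@@]1(C3=O)O | intermediate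
3 | 1-O-methyl-3,4-O-isopropylidenequinic acid 1,5-lactone | C1[C@@H](OC(C)(C)O2)[C@@H]2[C@H](O3)C[C@@]1(C3=O)OC | intermediate
4 | methyl 3,4-O-isopropylidene-1-O-methylquinate (5-OH free) | C1[C@@H](OC(C)(C)O2)[C@@H]2[C@H](O)C[C@@]1(C(=O)OC)OC | intermediate
5 | methyl 5-dehydro-3,4-O-isopropylidene-1-O-methylquinate (C5 ketone) | C1[C@@H](OC(C)(C)O2)[C@@H]2C(=O)C[C@@]1(C(=O)OC)OC | intermediate
6 | tert-butyldimethylsilyl enol ether of 5 (C5=C6) | C1[C@@H](OC(C)(C)O2)[C@@H]2C(O[Si](C)(C)C(C)(C)C)=C[C@@]1(C(=O)OC)OC | intermediate
7 | methyl 6-(tert-butyldimethylsilyloxy)-5-dehydro-3,4-O-isopropylidene-1-O-methylquinate (C6 epimers) | C1[C@@H](OC(C)(C)O2)[C@@H]2C(=O)C(O[Si](C)(C)C(C)(C)C)[C@@]1(C(=O)OC)OC | intermediate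
8 | 5-hydroxy compound from reduction of 7 (C5/C6 epimers) | C1[C@@H](OC(C)(C)O2)[C@@H]2C(O)C(O[Si](C)(C)C(C)(C)C)[C@@]1(C(=O)OC)OC | intermediate
9 | 5-O-methyl ether of 8 (C5/C6 epimers) | C1[C@@H](OC(C)(C)O2)[C@@H]2C(OC)C(O[Si](C)(C)C(C)(C)C)[C@@]1(C(=O)OC)OC | intermediate
10 | methyl (1S)-6-(tert-butyldimethylsilyloxy)-3,4-dihydroxy-1,5-dimethoxycyclohexane-1-carboxylate (C1, C3, C4 as in quinic acid; C5/C6 epimers) | C1[C@@H](O)[C@@H](O)C(OC)C(O[Si](C)(C)C(C)(C)C)[C@@]1(C(=O)OC)OC | intermediate
11 | methyl (2S)-3-(tert-butyldimethylsilyloxy)-2,4-dimethoxy-5-oxo-2-(2-oxoethyl)pentanoate (dialdehyde, not isolated) | O=CC[C@@](OC)(C(=O)OC)C(O[Si](C)(C)C(C)(C)C)C(OC)C=O | intermediate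
12 | methyl (1S)-2-(tert-butyldimethylsilyloxy)-5-formyl-4-hydroxy-1,3-dimethoxycyclopentane-1-carboxylate (epimers at C2–C5) | O=CC1C(O)C(OC)C(O[Si](C)(C)C(C)(C)C)[C@]1(OC)C(=O)OC | intermediate
13 | (E)-β-bromostyrene | Br/C=C/c1ccccc1 | starting material
14 | methyl (1S)-2-(tert-butyldimethylsilyloxy)-4-hydroxy-5-[(2E)-1-hydroxy-3-phenylprop-2-en-1-yl]-1,3-dimethoxycyclopentane-1-carboxylate | OC(/C=C/c1ccccc1)C1C(O)C(OC)C(O[Si](C)(C)C(C)(C)C)[C@]1(OC)C(=O)OC | intermediate
15 | methyl (1S)-2,4-dihydroxy-5-[(2E)-1-hydroxy-3-phenylprop-2-en-1-yl]-1,3-dimethoxycyclopentane-1-carboxylate | OC(/C=C/c1ccccc1)C1C(O)C(OC)C(O)[C@]1(OC)C(=O)OC | intermediate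
16 | methyl (1S,5Z)-2-hydroxy-5-[(2E)-1-hydroxy-3-phenylprop-2-en-1-ylidene]-1,3-dimethoxy-4-oxocyclopent-2-ene-1-carboxylate | COC(=O)[C@@]1(OC)C(O)=C(OC)C(=O)/C1=C(O)/C=C/c1ccccc1 | intermediate
17 | methyl (1S,5Z)-5-[(2E)-1-hydroxy-3-phenylprop-2-en-1-ylidene]-1,2,3-trimethoxy-4-oxocyclopent-2-ene-1-carboxylate (CNP0305038.1) | COC(=O)[C@@]1(OC)C(OC)=C(OC)C(=O)/C1=C(O)/C=C/c1ccccc1 | target

Total step count: 14. Longest linear sequence: 14 steps from (−)-quinic acid; (E)-β-bromostyrene enters in step 11.

Steps most likely to fail

Step 10 (key step). The enamine of the CH2CHO arm may expel the methoxy group at C1, or the aldol may lose water. The congested dialdehyde may also cyclise too slowly to outrun these eliminations. The fallback avoids enamines. It sets out from dialdehyde 11. The unbranched aldehyde is converted chemoselectively (TBSOTf, Et3N, −78 °C) into its silyl enol ether, methyl 3-(tert-butyldimethylsilyloxy)-2-[2-(tert-butyldimethylsilyloxy)ethenyl]-2,4-dimethoxy-5-oxopentanoate F1. An intramolecular Mukaiyama aldol addition onto the chelated α-methoxy aldehyde (MgBr2·OEt2, CH2Cl2, −78 °C), followed by aqueous work-up, should then return to 12.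

Step 13. Oxidation of the hindered C2 carbinol may stall, and while partly oxidised β-hydroxy ketone intermediates persist, methanol (from C1) or water may be lost by β-elimination. The fallback stages the oxidation and sets out from 15. MnO2 (CH2Cl2, rt) should oxidise only the allylic alcohol, giving methyl (1S)-2,4-dihydroxy-1,3-dimethoxy-5-[(2E)-3-phenylprop-2-enoyl]cyclopentane-1-carboxylate F2. The two ring carbinols of F2 are then oxidised quickly at 0 °C with Dess–Martin periodinane, which returns to 16.

Step 14. Methylation may occur at the wrong oxygen (O4 of the ring dione unit or the side-chain enol oxygen), or twice. The fallback replaces kinetic alkylation by thermodynamic control and sets out from 16, or from the crude mixture of methyl ethers. Equilibration in methanol with catalytic TsOH (acid-catalysed vinylogous esterification) should favour the ring enol ether that keeps the hydrogen-bonded β-diketone, which is 17. The fallback returns at 17 and makes no new compound (F0).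

Further compounds
F1 | step 10 | methyl 3-(tert-butyldimethylsilyloxy)-2-[2-(tert-butyldimethylsilyloxy)ethenyl]-2,4-dimethoxy-5-oxopentanoate | CC(C)(C)[Si](C)(C)OC=C[C@@](OC)(C(=O)OC)C(O[Si](C)(C)C(C)(C)C)C(OC)C=O
F2 | step 13 | methyl (1S)-2,4-dihydroxy-1,3-dimethoxy-5-[(2E)-3-phenylprop-2-enoyl]cyclopentane-1-carboxylate | O=C(/C=C/c1ccccc1)C1C(O)C(OC)C(O)[C@]1(OC)C(=O)OC
F0 | step 14 | none | none
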